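Substrate is left over in both earlier runs: at 20.0 h, target stands at 31% in cedar and 37% in alder, and alder gains 2 percentage points over its last interval against a scatter of 1.5 points.

| flask | substrate | coupling partner | capture agent | free catalyst | remark |
|---|---|---|---|---|---|
| cedar | 10 mM | 5 mM | 3 mM | 0.50 mM | run made earlier |
| alder | 10 mM | 20 mM | 3 mM | 0.50 mM | run made earlier |
| flask | 10 mM | 10.0 mM | 3.00 mM | 0.50 mM |  |

| run | time / h | target / % |
|---|---|---|
| cedar | 4.00 | 14 |
| cedar | 8.00 | 25 |
| cedar | 12.0 | 28 |
| cedar | 15.0 | 32 |
| cedar | 20.0 | 31 |
| alder | 2.00 | 13 |
| alder | 5.00 | 24 |
| alder | 10.0 | 34 |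
| alder | 15.0 | 35 |
| alder | 20.0 | 37 |

(readings scatter by 1.5 percentage points)

1. factor on the rate of making target when 10% of the substrate are converted if free catalyst is charged twice over
2. factor on the rate when 10% of the substrate are converted if free catalyst is charged at 5.0 mM instead

- the numbers in the tables scatter by 1.5 percentage points (one standard deviation)
- steps thought possible: coupling partner + free catalyst -> catalyst intermediate A; substrate + catalyst intermediate A -> catalyst intermediate B; catalyst intermediate B -> free catalyst + target; catalyst intermediate A + capture agent -> trapped intermediate
- no earlier run changes the charge of free catalyst; that part of a forecast is a guess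

With substrate over in both runs, the reading to carry is target at the last reading per catalyst charged. Averaged over the two runs it is 6.80 at 20.0 h; this is the turnover count by the last reading, with the scatter of the runs, and any catalyst still working at that time stands outside it.

Taken as a cost, it charges the flask 0.147 mM of catalyst by 10% conversion, leaving 0.353 mM working. If the rate follows working catalyst, this reckoning gives 2.42 for the doubled charge and 13.8 for 5.0 mM.

The forecast says 2.35 and 11, the second lower than this reckoning, because the large charge “is still in its first-cycle burst, with partner and substrate tied up”.

The flask gives 2.28 and 8.77, so the forecast of 11 stands higher by a factor of 1.25.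

    coupling partner + free catalyst → catalyst intermediate A (k = 0.200 M⁻¹ s⁻¹)
    substrate + catalyst intermediate A → catalyst intermediate B (k = 0.0560 M⁻¹ s⁻¹)
    catalyst intermediate B → free catalyst + target (k = 0.00270 s⁻¹)
    catalyst intermediate A + capture agent → trapped intermediate (k = 0.0200 M⁻¹ s⁻¹)

In the flask, trapped intermediate reaches 100% of the catalyst at 250 h with target at 40.0%, which makes 8.00 turnovers, more than the 6.80 read from the runs at 20.0 h, while 60.0% of the substrate still stands. The flask charged with 5.0 mM of free catalyst has, at the same conversion, 2.22% of its catalyst trapped, which is 9.03 as the ratio of substrate converted to catalyst lost, and 32.9% as free catalyst against 15.8% in the first flask, and it makes target at 4.23 mM h⁻¹ against 0.482 mM h⁻¹.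

(The earlier runs and the new flask are simulated for substances that don't exist.)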